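**Plan**

Locants: oxolane O1, C2 (bears ring B, the 3-methoxy-4-oxyphenyl ring), C3 and C4 (methyls), C5 (bears ring A, a 3,4-dimethoxyphenyl ring); side chain C7 (carbinol on ring C, the second 3,4-dimethoxyphenyl ring), C8 (aryl-ether carbon), C9 (methyl).
Retrosynthesis: the C9 methyl is drawn back to an N-acyl oxazolidinone carbonyl; C7–C8 is cut (aldol) to veratraldehyde and the aryloxyacetyl imide of ring B; the O–CH2 ether bond is cut to the oxolane phenol; C2–ring B is cut (aryllithium plus lactone); the lactone is opened to CO2, MeMgBr, propyne and veratraldehyde.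
Forward: ring A aldehyde, then propargylic alcohol, then butenolide (first ring; carbomagnesiation, carboxylation, lactonisation), then all-cis lactone, then ring B added and the hemiketal reduced to the oxolane, then phenol etherified, then C7–C8 joined, then C9 reduced to methyl.
Stereochemistry: C5 from a catalytic asymmetric alkynylation; C3 and C4 together by hydrogenation anti to the C5 aryl group; C2 by hydride delivery anti to the three cis substituents; C7 and C8 together in the auxiliary-controlled anti-aldol.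
Enabling feature: C8 carries the ring-B ether oxygen and a methyl (C9) that can be traced to a carbonyl carbon, so O–C8–C9 is an aryloxyacetyl unit with an enolisable C8 next to C7, the former aldehyde carbon of ring C; the erythro C7-hydroxy/C8-aryloxy pattern is an anti-aldol retron.

Key step: step 8

Remark: in step 1 the (R,R) enantiomer of the ProPhenol ligand is assumed to be the one that gives the (S)-carbinol from an aryl aldehyde; if the sense of induction is the reverse, the mirror-image ligand is used and nothing else changes.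
Abbreviation: ArO = 4-[(2S,3R,4S,5R)-5-(3,4-dimethoxyphenyl)-3,4-dimethyloxolan-2-yl]-2-methoxyphenoxy.

**Route**

Step 1
Reactants: 1 3,4-dimethoxybenzaldehyde (veratraldehyde); 2 propyne
Product: 3 (1S)-1-(3,4-dimethoxyphenyl)but-2-yn-1-ol
Conditions: (R,R)-ProPhenol (10 mol%), Me2Zn (3 equiv), Ph3PO (20 mol%), 2 (3 equiv), toluene, 0 °C
Reagents that add atoms: none
Why: Catalytic enantioselective alkynylation (zinc acetylide addition to an aryl aldehyde) in the chiral pocket of the dinuclear zinc–ProPhenol complex should deliver the propynyl group to one face of 1 and so set the carbinol centre, the future C5, as S.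

Step 2
Reactants: 3 (1S)-1-(3,4-dimethoxyphenyl)but-2-yn-1-ol
Product: 5 (5S)-5-(3,4-dimethoxyphenyl)-3,4-dimethylfuran-2(5H)-one, via oxamagnesacycle 4 (not isolated)
Conditions: MeMgBr (4 equiv), CuI (10 mol%), THF, 0 to 50 °C; CO2 (1 atm), 0 °C; 2 M HCl, rt
Reagents that add atoms: methylmagnesium bromide, C[Mg]Br; carbon dioxide, O=C=O
Why: Copper-catalysed hydroxyl-directed anti-carbomagnesiation of the propargylic alkoxide places the new methyl on the alkyne carbon next to the carbinol and magnesium on the far carbon in chelate 4, carboxylation of that C–Mg bond and acid lactonisation of the resulting cis hydroxy acid then close the butenolide, and the stereocentre stays untouched because it carries no acidic hydrogen until the lactone exists under acidic conditions.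

Step 3
Reactants: 5 (5S)-5-(3,4-dimethoxyphenyl)-3,4-dimethylfuran-2(5H)-one
Product: 6 (3R,4S,5R)-5-(3,4-dimethoxyphenyl)-3,4-dimethyloxolan-2-one (all-cis)
Conditions: H2 (3 atm), 5% Rh/Al2O3, EtOAc, rt
Reagents that add atoms: none
Why: Heterogeneous catalytic hydrogenation adds both hydrogens to the tetrasubstituted alkene from the face opposite the C5 aryl group, which sets C3 and C4 in one event cis to each other and to that aryl group by substrate control, while Rh in place of Pd holds back hydrogenolysis of the benzylic lactone C–O bond and alkene migration.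

Step 4
Reactants: 6 (3R,4S,5R)-5-(3,4-dimethoxyphenyl)-3,4-dimethyloxolan-2-one; 7 1-(benzyloxy)-4-bromo-2-methoxybenzene
Product: 9 (3R,4S,5R)-2-[4-(benzyloxy)-3-methoxyphenyl]-5-(3,4-dimethoxyphenyl)-3,4-dimethyloxolan-2-ol (anomeric mixture at C2), via aryllithium 8 (not isolated)
Conditions: 7, n-BuLi, THF, −78 °C; then 6, −78 °C; aq. NH4Cl
Reagents that add atoms: none
Why: Bromine–lithium exchange and a single 1,2-addition of the aryllithium to the lactone carbonyl at −78 °C, where the tetrahedral lithium alkoxide persists and the C3 hydrogen is not removed, should give the lactol on work-up, its new C2 centre being an inconsequential anomeric mixture.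

Step 5
Reactants: 9 (3R,4S,5R)-2-[4-(benzyloxy)-3-methoxyphenyl]-5-(3,4-dimethoxyphenyl)-3,4-dimethyloxolan-2-ol
Product: 10 (2S,3R,4S,5R)-2-[4-(benzyloxy)-3-methoxyphenyl]-5-(3,4-dimethoxyphenyl)-3,4-dimethyloxolane (all-cis)
Conditions: Et3SiH, BF3·OEt2, CH2Cl2, −78 °C; cold NaHCO3 quench
Reagents that add atoms: none
Why: Ionic hydrogenation of the lactol: BF3 ionises the hemiketal to the 2-aryl oxocarbenium ion and the silane delivers hydride to the face away from the three cis substituents on C3, C4 and C5, which sets C2 as S with ring B on the same side (all-cis) under kinetic control at low temperature.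

Step 6
Reactants: 10 (2S,3R,4S,5R)-2-[4-(benzyloxy)-3-methoxyphenyl]-5-(3,4-dimethoxyphenyl)-3,4-dimethyloxolane
Product: 11 4-[(2S,3R,4S,5R)-5-(3,4-dimethoxyphenyl)-3,4-dimethyloxolan-2-yl]-2-methoxyphenol
Conditions: H2 (1 atm), 10% Pd/C, EtOAc, rt
Reagents that add atoms: none
Why: Catalytic hydrogenolysis cleaves the benzyl aryl ether far faster than the hindered secondary benzylic C–O bonds of the oxolane, so the phenol should be freed with the four ring stereocentres intact.

Step 7
Reactants: 11 4-[(2S,3R,4S,5R)-5-(3,4-dimethoxyphenyl)-3,4-dimethyloxolan-2-yl]-2-methoxyphenol; 12 (4S)-4-benzyl-3-(chloroacetyl)-1,3-oxazolidin-2-one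
Product: 13 (4S)-4-benzyl-3-[(ArO)acetyl]-1,3-oxazolidin-2-one
Conditions: K2CO3, NaI (10 mol%), acetone, 40 °C
Reagents that add atoms: none
Why: Williamson ether synthesis with in situ Finkelstein activation: the phenoxide displaces the α-halide of the haloacetyl imide faster than it attacks the imide carbonyl, and no stereocentre is touched.

Step 8
Reactants: 13 (4S)-4-benzyl-3-[(ArO)acetyl]-1,3-oxazolidin-2-one; 1 3,4-dimethoxybenzaldehyde
Product: 15 (4S)-4-benzyl-3-[(2R,3R)-2-(ArO)-3-(3,4-dimethoxyphenyl)-3-hydroxypropanoyl]-1,3-oxazolidin-2-one, via silyl ether 14 (not isolated)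
Conditions: MgCl2 (20 mol%), Et3N (2 equiv), Me3SiCl (1.5 equiv), 1 (1.2 equiv), EtOAc, rt; then citric acid, MeOH, rt
Reagents that add atoms: none
Why: Proposed new method: MgCl2 binds both imide carbonyls of 13, Et3N removes one of the O–CH2–C(=O) hydrogens (made more acidic by the aryloxy group) to give the chelated Z-enolate of divalent magnesium, reversible addition to aldehyde 1 follows, and irreversible O-silylation of the magnesium aldolate by Me3SiCl gives 14 and returns MgCl2, after which mild acid methanolysis frees 15. The closest known reaction type is the MgCl2/Et3N/Me3SiCl-catalysed direct anti-aldol of N-propionyl oxazolidinones with aromatic aldehydes, whereas N-aryloxyacetyl oxazolidinones are known in the boron-mediated syn-aldol, so the extension to this α-oxygenated imide is the untested part. No ring is closed; the acyclic C7–C8 bond is formed. C8 is controlled by the auxiliary, because in the magnesium chelate the C4 benzyl group covers one enolate face and the aldehyde adds to the other (the sense of chelate-controlled alkylations), which gives 2R; C7 is controlled by the boat-like transition state in which the aldehyde is bound to the same magnesium, which leads to the anti (2R,3R) adduct that becomes the 7R,8S erythro unit once C9 is a methyl. The step needs anti over syn selectivity and aldol addition in preference to O-silylation of the enolate, and the non-enolisable aryl aldehyde 1, the remoteness of the four oxolane centres and the mildness of MgCl2 toward the benzylic ring ethers are expected to secure this.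

Step 9
Reactants: 15 (4S)-4-benzyl-3-[(2R,3R)-2-(ArO)-3-(3,4-dimethoxyphenyl)-3-hydroxypropanoyl]-1,3-oxazolidin-2-one
Product: 16 (1R,2S)-2-(ArO)-1-(3,4-dimethoxyphenyl)propane-1,3-diol
Conditions: LiBH4, MeOH (2 equiv), THF, 0 °C
Reagents that add atoms: none
Why: Reductive cleavage of the N-acyl oxazolidinone by LiBH4 (hydride attack at the exocyclic carbonyl and reduction of the aldehyde formed) gives the primary alcohol and frees the auxiliary without enolisation, so C7 and C8 are kept.

Step 10
Reactants: 16 (1R,2S)-2-(ArO)-1-(3,4-dimethoxyphenyl)propane-1,3-diol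
Product: 17 (2S,3R)-2-(ArO)-3-(3,4-dimethoxyphenyl)-3-hydroxypropyl 4-methylbenzenesulfonate
Conditions: TsCl (1.1 equiv), pyridine, CH2Cl2, 0 °C
Reagents that add atoms: 4-methylbenzenesulfonyl chloride, Cc1ccc(cc1)S(=O)(=O)Cl
Why: Selective sulfonylation (tosylation) of the primary C9 hydroxyl, which reacts much faster than the hindered secondary benzylic C7 hydroxyl at 0 °C.

Step 11
Reactants: 17 (2S,3R)-2-(ArO)-3-(3,4-dimethoxyphenyl)-3-hydroxypropyl 4-methylbenzenesulfonate
Product: 18 (1R,2S)-1-(3,4-dimethoxyphenyl)-2-{4-[(2S,3R,4S,5R)-5-(3,4-dimethoxyphenyl)-3,4-dimethyloxolan-2-yl]-2-methoxyphenoxy}propan-1-ol (target)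
Conditions: LiAlH4, THF, 0 °C to rt
Reagents that add atoms: none
Why: Hydride reduction of the primary sulfonate (SN2 displacement by LiAlH4) turns C9 into the methyl group without touching C7 or C8.

**Compound list**

1 | 3,4-dimethoxybenzaldehyde (veratraldehyde) | COc1ccc(C=O)cc1OC | starting material
2 | propyne | CC#C | starting material
3 | (1S)-1-(3,4-dimethoxyphenyl)but-2-yn-1-ol | COc1ccc([C@H](O)C#CC)cc1OC | intermediate
4 | (5S)-5-(3,4-dimethoxyphenyl)-3,4-dimethyl-2,5-dihydro-1,2-oxamagnesole (chelated alkenylmagnesium alkoxide, drawn halide-free; not isolated) | CC1=C(C)[C@H](c2ccc(OC)c(OC)c2)O[Mg]1 | intermediate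
5 | (5S)-5-(3,4-dimethoxyphenyl)-3,4-dimethylfuran-2(5H)-one | CC1=C(C)[C@H](c2ccc(OC)c(OC)c2)OC1=O | intermediate
6 | (3R,4S,5R)-5-(3,4-dimethoxyphenyl)-3,4-dimethyloxolan-2-one (all-cis) | O=C1O[C@@H](c2ccc(OC)c(OC)c2)[C@@H](C)[C@H]1C | intermediate
7 | 1-(benzyloxy)-4-bromo-2-methoxybenzene | COc1cc(Br)ccc1OCc1ccccc1 | starting material
8 | [4-(benzyloxy)-3-methoxyphenyl]lithium (not isolated) | COc1cc([Li])ccc1OCc1ccccc1 | intermediate
9 | (3R,4S,5R)-2-[4-(benzyloxy)-3-methoxyphenyl]-5-(3,4-dimethoxyphenyl)-3,4-dimethyloxolan-2-ol (C2 anomers, in equilibrium with the open hydroxy ketone) | COc1cc(C2(O)O[C@@H](c3ccc(OC)c(OC)c3)[C@@H](C)[C@H]2C)ccc1OCc1ccccc1 | intermediate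
10 | (2S,3R,4S,5R)-2-[4-(benzyloxy)-3-methoxyphenyl]-5-(3,4-dimethoxyphenyl)-3,4-dimethyloxolane | COc1cc([C@H]2O[C@@H](c3ccc(OC)c(OC)c3)[C@@H](C)[C@H]2C)ccc1OCc1ccccc1 | intermediate
11 | 4-[(2S,3R,4S,5R)-5-(3,4-dimethoxyphenyl)-3,4-dimethyloxolan-2-yl]-2-methoxyphenol | COc1cc([C@H]2O[C@@H](c3ccc(OC)c(OC)c3)[C@@H](C)[C@H]2C)ccc1O | intermediate
12 | (4S)-4-benzyl-3-(chloroacetyl)-1,3-oxazolidin-2-one | O=C(CCl)N1C(=O)OC[C@@H]1Cc1ccccc1 | starting material
13 | (4S)-4-benzyl-3-[(ArO)acetyl]-1,3-oxazolidin-2-one | COc1cc([C@H]2O[C@@H](c3ccc(OC)c(OC)c3)[C@@H](C)[C@H]2C)ccc1OCC(=O)N1C(=O)OC[C@@H]1Cc1ccccc1 | intermediate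
14 | trimethylsilyl ether of 15 at the C7 oxygen (not isolated) | COc1ccc([C@@H](O[Si](C)(C)C)[C@H](C(=O)N5C(=O)OC[C@@H]5Cc6ccccc6)Oc2ccc([C@H]3O[C@@H](c4ccc(OC)c(OC)c4)[C@@H](C)[C@H]3C)cc2OC)cc1OC | intermediate
15 | (4S)-4-benzyl-3-[(2R,3R)-2-(ArO)-3-(3,4-dimethoxyphenyl)-3-hydroxypropanoyl]-1,3-oxazolidin-2-one | COc1ccc([C@@H](O)[C@H](C(=O)N5C(=O)OC[C@@H]5Cc6ccccc6)Oc2ccc([C@H]3O[C@@H](c4ccc(OC)c(OC)c4)[C@@H](C)[C@H]3C)cc2OC)cc1OC | intermediate
16 | (1R,2S)-2-(ArO)-1-(3,4-dimethoxyphenyl)propane-1,3-diol | COc1ccc([C@@H](O)[C@H](CO)Oc2ccc([C@H]3O[C@@H](c4ccc(OC)c(OC)c4)[C@@H](C)[C@H]3C)cc2OC)cc1OC | intermediate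
17 | (2S,3R)-2-(ArO)-3-(3,4-dimethoxyphenyl)-3-hydroxypropyl 4-methylbenzenesulfonate | COc1ccc([C@@H](O)[C@H](COS(=O)(=O)c5ccc(C)cc5)Oc2ccc([C@H]3O[C@@H](c4ccc(OC)c(OC)c4)[C@@H](C)[C@H]3C)cc2OC)cc1OC | intermediate
18 | (1R,2S)-1-(3,4-dimethoxyphenyl)-2-{4-[(2S,3R,4S,5R)-5-(3,4-dimethoxyphenyl)-3,4-dimethyloxolan-2-yl]-2-methoxyphenoxy}propan-1-ol | COc1ccc([C@@H](O)[C@H](C)Oc2ccc([C@H]3O[C@@H](c4ccc(OC)c(OC)c4)[C@@H](C)[C@H]3C)cc2OC)cc1OC | target

**Step count and risks**

Total step count: 11. Longest linear sequence: 11 steps (1 to 18).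

Steps most likely to fail:

Step 8. The α-aryloxy oxygen may change the chelation pattern of the magnesium enolate and erode anti/syn or facial selectivity, or O-silylation of the enolate may outrun the aldol addition. The fallback uses known chemistry and sets out from phenol 11. Williamson alkylation with (4R)-4-benzyl-3-(chloroacetyl)-1,3-oxazolidin-2-one (K2CO3, NaI, acetone) gives the mirror-auxiliary imide (4R)-4-benzyl-3-[(ArO)acetyl]-1,3-oxazolidin-2-one F1. A boron-mediated syn-aldol with 1 (Bu2BOTf, iPr2NEt, CH2Cl2, −78 to 0 °C) gives (4R)-4-benzyl-3-[(2R,3S)-2-(ArO)-3-(3,4-dimethoxyphenyl)-3-hydroxypropanoyl]-1,3-oxazolidin-2-one F2, in which C8 is correct and C7 is epimeric. Mitsunobu inversion at C7 (4-nitrobenzoic acid, PPh3, DIAD, THF) gives (1R,2R)-2-(ArO)-3-[(4R)-4-benzyl-2-oxo-1,3-oxazolidin-3-yl]-1-(3,4-dimethoxyphenyl)-3-oxopropyl 4-nitrobenzoate F3. LiBH4 then removes both the auxiliary and the ester, and the route is rejoined at diol 16.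

Step 5. Deprotonation of the oxocarbenium ion to the enol ether and reprotonation may epimerise C3, the Lewis acid may ionise the benzylic ring carbons, or hydride delivery may be incompletely face-selective. The fallback sets out from hemiketal 9. Acid-catalysed dehydration (PPTS, toluene, 4 Å molecular sieves) gives (2R,3S)-5-[4-(benzyloxy)-3-methoxyphenyl]-2-(3,4-dimethoxyphenyl)-3,4-dimethyl-2,3-dihydrofuran F4. Hydrogenation (H2, Pd/C, EtOAc) then adds hydrogen to the enol-ether double bond from the face opposite the neighbouring methyl and aryl groups, which sets C2 and C3 together, and removes the benzyl group in the same operation. The route is rejoined at phenol 11.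

Step 2. Addition of the methyl Grignard reagent to the internal alkyne may be slow, the regiochemistry may reverse, or the alkenylmagnesium may be protonated before carboxylation. The fallback sets out from aldehyde 1. The same zinc–ProPhenol alkynylation with methyl propiolate gives methyl (4S)-4-(3,4-dimethoxyphenyl)-4-hydroxybut-2-ynoate F5. Syn-addition of Me2CuLi (THF, −78 °C), iodine capture of the alkenylcopper and acid lactonisation give (5S)-5-(3,4-dimethoxyphenyl)-3-iodo-4-methylfuran-2(5H)-one F6. Stille methylation (Me4Sn, Pd(PPh3)4, CuI, DMF) returns to butenolide 5.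

Further compounds
F1 | step 8 | (4R)-4-benzyl-3-[(ArO)acetyl]-1,3-oxazolidin-2-one | COc1cc([C@H]2O[C@@H](c3ccc(OC)c(OC)c3)[C@@H](C)[C@H]2C)ccc1OCC(=O)N1C(=O)OC[C@H]1Cc1ccccc1
F2 | step 8 | (4R)-4-benzyl-3-[(2R,3S)-2-(ArO)-3-(3,4-dimethoxyphenyl)-3-hydroxypropanoyl]-1,3-oxazolidin-2-one | COc1ccc([C@H](O)[C@H](C(=O)N5C(=O)OC[C@H]5Cc6ccccc6)Oc2ccc([C@H]3O[C@@H](c4ccc(OC)c(OC)c4)[C@@H](C)[C@H]3C)cc2OC)cc1OC
F3 | step 8 | (1R,2R)-2-(ArO)-3-[(4R)-4-benzyl-2-oxo-1,3-oxazolidin-3-yl]-1-(3,4-dimethoxyphenyl)-3-oxopropyl 4-nitrobenzoate | COc1ccc([C@@H](OC(=O)c7ccc(cc7)[N+](=O)[O-])[C@H](C(=O)N5C(=O)OC[C@H]5Cc6ccccc6)Oc2ccc([C@H]3O[C@@H](c4ccc(OC)c(OC)c4)[C@@H](C)[C@H]3C)cc2OC)cc1OC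
F4 | step 5 | (2R,3S)-5-[4-(benzyloxy)-3-methoxyphenyl]-2-(3,4-dimethoxyphenyl)-3,4-dimethyl-2,3-dihydrofuran | COc1cc(C2=C(C)[C@H](C)[C@H](c3ccc(OC)c(OC)c3)O2)ccc1OCc1ccccc1
F5 | step 2 | methyl (4S)-4-(3,4-dimethoxyphenyl)-4-hydroxybut-2-ynoate | COc1ccc([C@H](O)C#CC(=O)OC)cc1OC
F6 | step 2 | (5S)-5-(3,4-dimethoxyphenyl)-3-iodo-4-methylfuran-2(5H)-one | IC1=C(C)[C@H](c2ccc(OC)c(OC)c2)OC1=O
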